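Start with a subtraction. Protic impurity takes coupling partner one for one, so of the 14.3 mM charged to east, 12.1 mM is usable. Call usable coupling partner minus substrate charged the reagent margin, 1.10 mM: its sign names the limiting reagent, and when substrate is limiting its size is the coupling partner that stays free once the substrate has gone, before target and decomposition product take their share.

| flask | substrate | coupling partner | protic impurity | temperature | remark | time |
|---|---|---|---|---|---|---|
| ash | 11 mM | 14.3 mM | 2.2 mM | 5 °C | run made earlier |  |
| cedar | 15 mM | 14.3 mM | 2.2 mM | 20 °C | run made earlier |  |
| elm | 24 mM | 14.3 mM | 2.2 mM | 5 °C | run made earlier |  |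
| north-east | 11 mM | 14.3 mM (fed, over 10 d) | 2.20 mM | 20 °C | all else is in the flask from the start; the feed brings no volume worth counting | 25 d |
| east | 11 mM | 14.3 mM (fed, over 25 h) | 2.20 mM | 20 °C | all else is in the flask from the start; the feed brings no volume worth counting | 25 d |
| north-west | 11 mM | 14.3 mM (fed, over 10 d) | 2.20 mM |  | the addition at −20 °C, then warmed to 20 °C; the feed brings no volume worth counting | 25 d |
| north | 11 mM (fed, over 10 d) | 14.3 mM | 2.20 mM | 20 °C | all else is in the flask from the start; the feed brings no volume worth counting | 25 d |

| run | time / d | side product / % | target / % | substrate / % |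
|---|---|---|---|---|
| ash | 5.00 | 2 | 0 | 79 |
| ash | 10.0 | 11 | 5 | 65 |
| ash | 15.0 | 22 | 5 | 59 |
| ash | 20.0 | 31 | 4 | 56 |
| ash | 25.0 | 40 | 1 | 46 |
| ash | 30.0 | 41 | 4 | 39 |
| cedar | 5.00 | 42 | 0 | 49 |
| cedar | 10.0 | 59 | 3 | 36 |
| cedar | 15.0 | 65 | 4 | 32 |
| cedar | 20.0 | 68 | 6 | 31 |
| cedar | 25.0 | 71 | 3 | 29 |
| cedar | 30.0 | 73 | 0 | 25 |
| elm | 5.00 | 4 | 2 | 80 |
| elm | 8.00 | 9 | 2 | 76 |
| elm | 12.0 | 14 | 2 | 71 |
| elm | 20.0 | 23 | 0 | 64 |
| elm | 40.0 | 37 | 5 | 54 |
| elm | 60.0 | 46 | 2 | 51 |

(readings scatter by 2 percentage points)

- what is said of target includes crystals
- crystals is a solid; its amount is given per volume of the solution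
- steps under discussion: substrate + coupling partner <-> intermediate A; intermediate A <-> intermediate B; coupling partner + intermediate A -> target; intermediate B -> side product; coupling partner + protic impurity -> quenched reagent; coupling partner -> decomposition product; crystals <-> target

- the flask that comes out highest in amount of side product, in percent of the substrate charged, or "all alike" when all lie within 1.5 percentage points (north-east / east / north-west / north / all alike)
- side product at the end, in percent of the substrate charged, north-east
- side product at the end, in percent of the substrate charged, east
- side product at the end, in percent of the substrate charged, north-west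
- side product at the end, in percent of the substrate charged, north

The elm run tests this correction: from 24 mM of substrate it has lost 11.8 mM by 60.0 d, a reading close to the usable amount.

Cedar looks nearly the same as east, with the same temperature, coupling partner and impurity, but it holds 15 mM of substrate against 11 mM, and its coupling partner is in the flask from the start, whereas east's is fed over 25 h. Cedar's substrate charge turns its margin to −2.90 mM, so in cedar the coupling partner is limiting: side product is capped near 80.7% of the substrate and reads 73% at 30.0 d, with substrate reading 25% against a floor of 19.3%.

In east the margin is positive, so substrate is the limiting reagent and the question is how far the rate carries it in 25 d. Cedar's substrate at 5.00 d, put through the integrated second-order law with the impurity counted as quenched from the start, gives as a reading a second-order half-life of 4.59 d for east's charge. East's margin is smaller than its charge and its feed shorter than the run, so I treat the two reagents as equal and as present from the start, which leaves 15.5% of the substrate at 25 d. My reckoning thus has 84.5% consumed in east, and side product stands below that by the target and intermediates. East's feed of 25 h is shorter than the 10 d of the others, so I expect it highest.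

The forecast also names east, with 77% for north-east, 81% for east, 74% for north-west and 79% for north, holding that “the 25 d result is kinetically limited, not stoichiometrically”. Where I have 84.5% consumed in east, it has about 88%.

The flasks give 79.2% in north-east, 82.1% in east, 73.2% in north-west and 77.8% in north, with east highest.

    substrate + coupling partner ⇌ intermediate A (K = 37.0 /M, k = 2.40 × 10⁻⁴ /M/s, Ea = 70.0 kJ/mol, ΔH = −2.00 kJ/mol)
    intermediate A ⇌ intermediate B (K = 10.0, k = 7.80 × 10⁻⁵ /s, Ea = 99.0 kJ/mol, ΔH = −62.0 kJ/mol)
    coupling partner + intermediate A → target (k = 2.70 × 10⁻⁴ /M/s, Ea = 58.0 kJ/mol)
    intermediate B → side product (k = 1.10 × 10⁻⁵ /s, Ea = 91.0 kJ/mol)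
    coupling partner + protic impurity → quenched reagent (k = 0.00260 /M/s, Ea = 48.0 kJ/mol)
    coupling partner → decomposition product (k = 7.00 × 10⁻⁹ /s, Ea = 111 kJ/mol)
    crystals ⇌ target, rate k7*(cs7 - [target]) while solid is left; crystals form when [target] > cs7 (solubility = 0.400 mM, k = 3.40 × 10⁻⁴ /s)
    (constants at 20 °C)

East has not come to rest at 25.0 d: substrate stands at 14.0% and side product at 82.1%. At 250 d side product reaches 96.4% and substrate 0.367%. The margin, less 0.359 mM of target and 0.187 mM of decomposition product, plus the remaining substrate, then comes to 0.594 mM, and east holds 0.594 mM of coupling partner. North-east, with the same charges and so the same margin, comes at 250 d to 0.681 mM by this sum and holds 0.681 mM of coupling partner.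

(All runs stem from a simulated flask for an exercise, noise included.)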